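**Retrosynthetic overview**
1. Target 12 ⇐ hydrogenolysis of two catechol diphenylmethylene ketals ⇐ monoacetate 11 ⇐ C2-symmetric anti-diol 9, whose two hydroxyls are homotopic, so mono-acetylation can give only one compound.
2. Diol 9 ⇐ oxidation of 1,3-bis(boronate) 8 ⇐ two-directional C3–C4 / C4–C5 disconnection: CH2(Bpin)2 (5) supplies C4 and is homologated twice by the sparteine-generated α-oxygenated organolithium 6, which sets both stereocentres.
3. Organolithium 6 ⇐ TIB ester 4 (TIB = 2,4,6-triisopropylbenzoyl) ⇐ alcohol 3 ⇐ methyl dihydrocaffeate 1 (ketal protection, reduction).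
4. Rings: no skeletal ring is formed and both arene rings are bought. Only the two protecting benzodioxole rings (step 1) and a transient 1,3-dioxane orthoester (step 5) are made, and both are opened again.

Assumption: both carbinol centres of the target are R as read from the SMILES (the anti diol, mono-acetylated); 1, 5, (−)-sparteine and 2,4,6-triisopropylbenzoic acid are taken as catalogue items.

**Route**

Step 1
Reactants: 1 methyl 3-(3,4-dihydroxyphenyl)propanoate
Product: 2 methyl 3-(2,2-diphenyl-1,3-benzodioxol-5-yl)propanoate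
Conditions: Ph2CCl2 (1.5 equiv), neat, 170 °C, 30 min, N2 sweep
Reagents that add atoms: dichlorodiphenylmethane, ClC(Cl)(c1ccccc1)c1ccccc1
Why: Catechol ketalisation with a gem-dichloride (double O-alkylation through the diphenyl-stabilised cation, HCl driven off thermally) gives a benzodioxole with no acidic C–H that tolerates organolithium, peroxide and mild acid and is later removed by hydrogenolysis; no stereocentre is involved.

Step 2
Reactants: 2 methyl 3-(2,2-diphenyl-1,3-benzodioxol-5-yl)propanoate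
Product: 3 3-(2,2-diphenyl-1,3-benzodioxol-5-yl)propan-1-ol
Conditions: LiAlH4, THF, 0 °C → rt; Fieser work-up
Reagents that add atoms: none
Why: LiAlH4 reduction of the ester to the primary alcohol, with the ketal inert to hydride.

Step 3
Reactants: 3 3-(2,2-diphenyl-1,3-benzodioxol-5-yl)propan-1-ol
Product: 4 3-(2,2-diphenyl-1,3-benzodioxol-5-yl)propyl 2,4,6-triisopropylbenzoate
Conditions: 2,4,6-triisopropylbenzoic acid (1.1 equiv), PPh3, DIAD, THF, 0 °C → rt
Reagents that add atoms: 2,4,6-triisopropylbenzoic acid, CC(C)c1cc(C(C)C)c(C(=O)O)c(C(C)C)c1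
Why: Mitsunobu esterification of the primary alcohol installs the hindered TIB ester, whose shielded carbonyl resists s-BuLi addition, directs α-lithiation and later serves as the leaving group in the 1,2-shift.

Step 4
Reactants: 4 3-(2,2-diphenyl-1,3-benzodioxol-5-yl)propyl 2,4,6-triisopropylbenzoate (2.5 equiv); 5 bis(4,4,5,5-tetramethyl-1,3,2-dioxaborolan-2-yl)methane (1.0 equiv)
Product: 9 (3R,5R)-1,7-bis(2,2-diphenyl-1,3-benzodioxol-5-yl)heptane-3,5-diol, via (S)-lithiated TIB ester 6 (not isolated), via 1,2-bis(boronate) 7 (not isolated), via 1,3-bis(boronate) 8 (not isolated)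
Conditions: s-BuLi (2.4 equiv), (−)-sparteine (2.5 equiv), Et2O, −78 °C, 5 h; 5, −78 °C, 2 h, then → 35 °C, 3 h; NaOH (2 M aq), H2O2 (30%), THF, 0 °C → rt
Reagents that add atoms: sec-butyllithium, [Li]C(C)CC (the lithium of intermediate 6); hydrogen peroxide, OO (the two hydroxyl oxygens)
Why: Sparteine-mediated asymmetric deprotonation (Hoppe) removes the pro-S proton of 4 to give the configurationally stable α-oxygenated organolithium 6, a carbinol carbanion of reversed polarity; it attacks boron of 5 with retention and the boronate undergoes a stereospecific 1,2-metallate (Matteson-type) shift of the CH2B group with inversion and loss of the TIB carboxylate to give 7, whose less hindered primary boronate repeats the sequence to give 8, so that two C–Li carbons are joined to the C–B carbon of the linchpin, both stereocentres are fixed as R by the reagent (the minor enantiomer of 6 ends up mostly in the separable meso diol), and peroxide oxidation replaces each boron by OH with retention (lithiation–borylation–oxidation).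

Step 5
Reactants: 9 (3R,5R)-1,7-bis(2,2-diphenyl-1,3-benzodioxol-5-yl)heptane-3,5-diol
Product: 11 (3R,5R)-1,7-bis(2,2-diphenyl-1,3-benzodioxol-5-yl)-5-hydroxyheptan-3-yl acetate, via cyclic orthoester 10 (not isolated)
Conditions: MeC(OMe)3 (1.5 equiv), PPTS (5 mol%), CH2Cl2, rt, 1 h; then H2O, rt, 30 min
Reagents that add atoms: trimethyl orthoacetate, CC(OC)(OC)OC; water, O
Why: Acid-catalysed orthoester exchange gives the six-membered cyclic orthoester 10, whose hydrolysis through the dioxanylium ion opens to exactly one acetate and one free hydroxyl (orthoester-mediated mono-acylation); because 9 is C2-symmetric, either ring opening and any later acyl migration give the same compound, and no stereocentre is touched.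

Step 6
Reactants: 11 (3R,5R)-1,7-bis(2,2-diphenyl-1,3-benzodioxol-5-yl)-5-hydroxyheptan-3-yl acetate
Product: 12 (3R,5R)-1,7-bis(3,4-dihydroxyphenyl)-5-hydroxyheptan-3-yl acetate (CNP0132541.1)
Conditions: H2 (1 atm), 10% Pd/C, THF/EtOAc, rt; degassed work-up
Reagents that add atoms: none
Why: Catalytic hydrogenolysis of the doubly benzylic C–O bonds of both diphenylmethylene ketals releases the catechols and diphenylmethane under neutral conditions that leave the secondary acetate, the free alcohol and both stereocentres untouched.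

**Compound list**
1 | methyl 3-(3,4-dihydroxyphenyl)propanoate | COC(=O)CCc1ccc(O)c(O)c1 | starting material
2 | methyl 3-(2,2-diphenyl-1,3-benzodioxol-5-yl)propanoate | COC(=O)CCc1ccc2c(c1)OC(O2)(c1ccccc1)c1ccccc1 | intermediate
3 | 3-(2,2-diphenyl-1,3-benzodioxol-5-yl)propan-1-ol | OCCCc1ccc2c(c1)OC(O2)(c1ccccc1)c1ccccc1 | intermediate
4 | 3-(2,2-diphenyl-1,3-benzodioxol-5-yl)propyl 2,4,6-triisopropylbenzoate | CC(C)c1cc(C(C)C)c(C(=O)OCCCc2ccc3c(c2)OC(O3)(c2ccccc2)c2ccccc2)c(C(C)C)c1 | intermediate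
5 | bis(4,4,5,5-tetramethyl-1,3,2-dioxaborolan-2-yl)methane | CC1(C)OB(CB2OC(C)(C)C(C)(C)O2)OC1(C)C | starting material
6 | (S)-1-lithio-3-(2,2-diphenyl-1,3-benzodioxol-5-yl)propyl 2,4,6-triisopropylbenzoate, (−)-sparteine complex | [Li][C@@H](CCc1ccc2c(c1)OC(O2)(c1ccccc1)c1ccccc1)OC(=O)c1c(C(C)C)cc(C(C)C)cc1C(C)C | intermediate
7 | (S)-2,2'-[4-(2,2-diphenyl-1,3-benzodioxol-5-yl)butane-1,2-diyl]bis(4,4,5,5-tetramethyl-1,3,2-dioxaborolane) | CC1(C)OB(OC1(C)C)[C@H](CCc1ccc2c(c1)OC(O2)(c1ccccc1)c1ccccc1)CB1OC(C)(C)C(C)(C)O1 | intermediate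
8 | 2,2'-[(3R,5R)-1,7-bis(2,2-diphenyl-1,3-benzodioxol-5-yl)heptane-3,5-diyl]bis(4,4,5,5-tetramethyl-1,3,2-dioxaborolane) | CC1(C)OB(OC1(C)C)[C@H](CCc1ccc2c(c1)OC(O2)(c1ccccc1)c1ccccc1)C[C@H](B1OC(C)(C)C(C)(C)O1)CCc1ccc2c(c1)OC(O2)(c1ccccc1)c1ccccc1 | intermediate
9 | (3R,5R)-1,7-bis(2,2-diphenyl-1,3-benzodioxol-5-yl)heptane-3,5-diol | O[C@H](CCc1ccc2c(c1)OC(O2)(c1ccccc1)c1ccccc1)C[C@H](O)CCc1ccc2c(c1)OC(O2)(c1ccccc1)c1ccccc1 | intermediate
10 | (4R,6R)-4,6-bis[2-(2,2-diphenyl-1,3-benzodioxol-5-yl)ethyl]-2-methoxy-2-methyl-1,3-dioxane | COC1(C)O[C@H](CCc2ccc3c(c2)OC(O3)(c2ccccc2)c2ccccc2)C[C@@H](CCc2ccc3c(c2)OC(O3)(c2ccccc2)c2ccccc2)O1 | intermediate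
11 | (3R,5R)-1,7-bis(2,2-diphenyl-1,3-benzodioxol-5-yl)-5-hydroxyheptan-3-yl acetate | CC(=O)O[C@H](CCc1ccc2c(c1)OC(O2)(c1ccccc1)c1ccccc1)C[C@H](O)CCc1ccc2c(c1)OC(O2)(c1ccccc1)c1ccccc1 | intermediate
12 | (3R,5R)-1,7-bis(3,4-dihydroxyphenyl)-5-hydroxyheptan-3-yl acetate | CC(=O)O[C@H](CCc1ccc(O)c(O)c1)C[C@H](O)CCc1ccc(O)c(O)c1 | target

**Step count**
Total steps: 6. Longest linear sequence: 6 (1 → 2 → 3 → 4 → 9 → 11 → 12); 5 is bought and enters at step 4.

**Steps most likely to fail, with fallbacks**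

Step 4 carries the most risk. Both homologations must run in one flask before the excess of 6 decays, 6 must form without competing lithiation of the benzodioxole ring, and the anti:meso ratio rests on the enantiomeric ratio of 6 (about 97:3 would give roughly 94:6 before chromatography). If the second homologation lags, crude 7 can be re-exposed to a fresh charge of 6 before oxidation. The fallback sets the first C–B stereocentre by catalysis instead; it sets out from alcohol 3 and comes back to the route at 7. Dess–Martin oxidation of 3 gives 3-(2,2-diphenyl-1,3-benzodioxol-5-yl)propanal F1. Wittig methylenation (Ph3PCH3Br, KOtBu, THF) gives 5-(but-3-en-1-yl)-2,2-diphenyl-1,3-benzodioxole F2. Enantioselective alkene diboration (Pt(dba)3 as a zerovalent platinum source, the TADDOL-derived phenylphosphonite enantiomer that leads to the S product, B2pin2, THF, 60 °C) gives 7 as an isolated, purified compound. A single lithiation–borylation with 1.3 equiv of 6 at the primary boronate of 7 then gives 8, and oxidation gives 9.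

Step 5 may give an incomplete or slow orthoester, because the anti diol forces the dioxane into a twist-boat, and prolonged acid could start to attack the ketals. The fallback sets out from 9 and comes back at 11 without acid. Heating 9 with Bu2SnO (toluene, reflux, water removal) gives the stannylene acetal (4R,6R)-2,2-dibutyl-4,6-bis[2-(2,2-diphenyl-1,3-benzodioxol-5-yl)ethyl]-1,3,2-dioxastanninane F3. Treating F3 with acetyl chloride (1.0 equiv, CH2Cl2, 0 °C) acylates one tin-activated oxygen only, and aqueous KF work-up gives 11.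

Step 6 may be sluggish at the hindered diphenylmethylene carbon, and the free catechol acetate is air-sensitive on isolation. The fallback exchanges the phenol protection so that the last step is a buffered fluoride desilylation; it sets out from 9 and comes back at 12.
- Hot aqueous acetic acid (AcOH/H2O 4:1, 100 °C; no acetate is present yet) cleaves both ketals to (3R,5R)-1,7-bis(3,4-dihydroxyphenyl)heptane-3,5-diol F4.
- TBSCl (4.4 equiv) and imidazole in CH2Cl2/DMF at 0 °C silylate the four phenols in preference to the hindered secondary alcohols, giving (3R,5R)-1,7-bis[3,4-bis(tert-butyldimethylsilyloxy)phenyl]heptane-3,5-diol F5.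
- Trimethyl orthoacetate/PPTS gives the cyclic orthoester (4R,6R)-4,6-bis{2-[3,4-bis(tert-butyldimethylsilyloxy)phenyl]ethyl}-2-methoxy-2-methyl-1,3-dioxane F6, and water opens it to (3R,5R)-1,7-bis[3,4-bis(tert-butyldimethylsilyloxy)phenyl]-5-hydroxyheptan-3-yl acetate F7.
- Et3N·3HF in THF removes the four silyl groups to give 12.

**Further compounds**
F1 | step 4 | 3-(2,2-diphenyl-1,3-benzodioxol-5-yl)propanal | O=CCCc1ccc2c(c1)OC(O2)(c1ccccc1)c1ccccc1
F2 | step 4 | 5-(but-3-en-1-yl)-2,2-diphenyl-1,3-benzodioxole | C=CCCc1ccc2c(c1)OC(O2)(c1ccccc1)c1ccccc1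
F3 | step 5 | (4R,6R)-2,2-dibutyl-4,6-bis[2-(2,2-diphenyl-1,3-benzodioxol-5-yl)ethyl]-1,3,2-dioxastanninane | CCCC[Sn]1(CCCC)O[C@H](CCc2ccc3c(c2)OC(O3)(c2ccccc2)c2ccccc2)C[C@@H](CCc2ccc3c(c2)OC(O3)(c2ccccc2)c2ccccc2)O1
F4 | step 6 | (3R,5R)-1,7-bis(3,4-dihydroxyphenyl)heptane-3,5-diol | O[C@H](CCc1ccc(O)c(O)c1)C[C@H](O)CCc1ccc(O)c(O)c1
F5 | step 6 | (3R,5R)-1,7-bis[3,4-bis(tert-butyldimethylsilyloxy)phenyl]heptane-3,5-diol | O[C@H](CCc1ccc(O[Si](C)(C)C(C)(C)C)c(O[Si](C)(C)C(C)(C)C)c1)C[C@H](O)CCc1ccc(O[Si](C)(C)C(C)(C)C)c(O[Si](C)(C)C(C)(C)C)c1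
F6 | step 6 | (4R,6R)-4,6-bis{2-[3,4-bis(tert-butyldimethylsilyloxy)phenyl]ethyl}-2-methoxy-2-methyl-1,3-dioxane | COC1(C)O[C@H](CCc2ccc(O[Si](C)(C)C(C)(C)C)c(O[Si](C)(C)C(C)(C)C)c2)C[C@@H](CCc2ccc(O[Si](C)(C)C(C)(C)C)c(O[Si](C)(C)C(C)(C)C)c2)O1
F7 | step 6 | (3R,5R)-1,7-bis[3,4-bis(tert-butyldimethylsilyloxy)phenyl]-5-hydroxyheptan-3-yl acetate | CC(=O)O[C@H](CCc1ccc(O[Si](C)(C)C(C)(C)C)c(O[Si](C)(C)C(C)(C)C)c1)C[C@H](O)CCc1ccc(O[Si](C)(C)C(C)(C)C)c(O[Si](C)(C)C(C)(C)C)c1
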